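**Strategy**

Everything rests on cutting C6–C7 and C7–C8: carbinol carbon C7 sits between two methylenes whose outer neighbours C5 and C9 both carry oxygen, so C7 is introduced as a 1,3-dithiane acyl-anion linchpin between two terminal epoxides. One flask joins C3–C6 and C8–C26 through a solvent-triggered 1,4-Brook shift, leaving O5 silylated, O9 free and C5, C9 and C11 already set. The precursors are 2-silyl-1,3-dithiane, (S)-2-allyloxirane and a syn β-silyloxy epoxide; both epoxides come from a single batch of (S)-2-allyloxirane. The free O9 hydroxyl then directs reduction at C7, and the dihydropyranone ring (O5, C1–C5) is closed in the final acid step.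

Key step: step 9

Remark on numbering: C1 is the lactone carbonyl carbon, C2=C3 the ring alkene, C5 the ring carbinol carbon, C7, C9 and C11 the side-chain carbinol carbons, C12–C26 the pentadecyl tail; On is the oxygen on Cn. The target is the all-syn (5S,7R,9R,11R) isomer.

Remark on the precursor design: at C5 and at C11 the oxygen, the allyl-side CH2 and the epoxide-side CH2 have the same spatial arrangement. (S)-2-Allyloxirane 4 therefore serves as fragment 1 and, after opening with a tetradecyl nucleophile, as the source of C11 in fragment 2, so only (S)-epichlorohydrin is needed.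

**Route**

Step 1
Reactants: 1 (S)-epichlorohydrin + 2 vinylmagnesium bromide
Product: 3 (S)-1-chloropent-4-en-2-ol
Conditions: CuI (10 mol %), THF, −78 → −20 °C; aq. NH4Cl
Reagents that add atoms: none
Why: Copper-catalysed Grignard opening of the epoxide takes place at the unsubstituted ring carbon faster than chloride displacement, so the stereocentre of 1 is carried over untouched.

Step 2
Reactants: 3 (S)-1-chloropent-4-en-2-ol
Product: 4 (S)-2-allyloxirane (fragment 1)
Conditions: powdered NaOH, Et2O, rt; distillation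
Reagents that add atoms: none
Why: Intramolecular Williamson etherification (3-exo-tet displacement of chloride by the alkoxide) re-forms an epoxide without breaking a bond at the stereocentre.

Step 3
Reactants: 5 1-bromotetradecane + 4 (S)-2-allyloxirane
Product: 7 (R)-nonadec-1-en-4-ol, via tetradecylmagnesium bromide 6 (not isolated)
Conditions: Mg, THF, 45 °C; then CuI (10 mol %), 4, THF, −40 → 0 °C; aq. NH4Cl
Reagents that add atoms: none
Why: Copper-catalysed Grignard opening of a monosubstituted epoxide occurs at the terminal CH2, so C11 is retained from 4 (the descriptor changes from S to R only through the CIP priorities).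

Step 4
Reactants: 7 (R)-nonadec-1-en-4-ol
Product: 8 tert-butyl (R)-nonadec-1-en-4-yl carbonate
Conditions: Boc2O, DMAP, MeCN, rt
Reagents that add atoms: di-tert-butyl dicarbonate, CC(C)(C)OC(=O)OC(=O)OC(C)(C)C
Why: DMAP-catalysed acylation of the secondary alcohol installs the tert-butyl carbonate that acts as the internal oxygen nucleophile in the next step.

Step 5
Reactants: 8 tert-butyl (R)-nonadec-1-en-4-yl carbonate
Product: 9 (4R,6R)-4-(iodomethyl)-6-pentadecyl-1,3-dioxan-2-one (cis)
Conditions: IBr, PhMe, −85 °C; aq. Na2S2O3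
Reagents that add atoms: iodine monobromide, IBr
Why: Iodocarbonate cyclisation (halocyclisation of a homoallylic tert-butyl carbonate): the carbonyl oxygen captures the iodonium ion at C9 (6-exo) through a chair-like transition state with the pentadecyl group equatorial, which should set C9 syn to C11, and the tert-butyl cation is lost.

Step 6
Reactants: 9 (4R,6R)-4-(iodomethyl)-6-pentadecyl-1,3-dioxan-2-one
Product: 10 (R)-1-[(R)-oxiran-2-yl]heptadecan-2-ol
Conditions: K2CO3, MeOH, rt
Reagents that add atoms: none
Why: Methanolysis of the cyclic carbonate frees the C9 alkoxide next to the primary iodide, which closes the epoxide by intramolecular Williamson displacement at C8, so C9 and C11 are not touched.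

Step 7
Reactants: 10 (R)-1-[(R)-oxiran-2-yl]heptadecan-2-ol
Product: 11 tert-butyldimethyl({(R)-1-[(R)-oxiran-2-yl]heptadecan-2-yl}oxy)silane (fragment 2)
Conditions: TBSCl, imidazole, DMF, rt
Reagents that add atoms: tert-butyldimethylsilyl chloride, CC(C)(C)[Si](C)(C)Cl
Why: Imidazole-mediated silylation of the secondary alcohol is non-acidic and leaves the epoxide intact; capping O11 also prevents hemiketal formation once the C7 ketone is unmasked.

Step 8
Reactants: 12 1,3-dithiane
Product: 14 2-(tert-butyldimethylsilyl)-1,3-dithiane, via 2-lithio-1,3-dithiane 13 (not isolated)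
Conditions: n-BuLi, THF, −30 °C; TBSCl, −78 °C → rt
Reagents that add atoms: tert-butyldimethylsilyl chloride, CC(C)(C)[Si](C)(C)Cl
Why: Corey–Seebach lithiation of the dithiane at C2 followed by C-silylation with the silyl chloride.

Step 9
Reactants: 14 2-(tert-butyldimethylsilyl)-1,3-dithiane + 4 (S)-2-allyloxirane + 11 fragment 2
Product: 18 2-[(S)-2-(tert-butyldimethylsilyloxy)pent-4-en-1-yl]-2-[(2R,4R)-4-(tert-butyldimethylsilyloxy)-2-hydroxynonadecyl]-1,3-dithiane, via lithiated silyl dithiane 15 (not isolated), via lithium alkoxide 16 (not isolated), via dithianyl anion 17 (not isolated)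
Conditions: t-BuLi, Et2O, −78 → −45 °C; 4, −78 → −25 °C; 11, HMPA, Et2O, −78 → −30 °C; aq. NH4Cl
Reagents that add atoms: none
Why: t-BuLi deprotonates 14 to 15, which opens 4 at its unsubstituted carbon C6 in ether, where lithium alkoxide 16 persists; adding HMPA together with 11 triggers the 1,4-Brook shift of silicon from C7 to O5, and the resulting anion 17 opens 11 at C8. The closest known reaction type is the one-flask, solvent-controlled coupling of a 2-silyl-1,3-dithiane with two different terminal epoxides (anion relay). No ring closes and no stereocentre is created: C5, C9 and C11 arrive intact in the epoxides because only the CH2 termini are attacked. Terminal regioselectivity is secured by the monosubstituted epoxides and the bulky dithianyl anions. The order of bond formation is secured by the ether-to-HMPA switch and by equimolar 15 and 4, with 11 limiting. Silyl scrambling from O11 to the new O9 alkoxide is suppressed by protonating the mixture cold.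

Step 10
Reactants: 18 bis-silyl hydroxy dithiane
Product: 19 (4S,8R,10R)-4,10-bis(tert-butyldimethylsilyloxy)-8-hydroxypentacos-1-en-6-one
Conditions: MeI, CaCO3, MeCN/H2O (9:1), 45 °C
Reagents that add atoms: water, O
Why: S-Methylation of the dithiane and hydrolysis of the sulfonium intermediates under CaCO3 buffering unmask the C7 ketone under neutral conditions that spare the silyl ethers, the terminal alkene and the β-hydroxy ketone.

Step 11
Reactants: 19 β-hydroxy ketone
Product: 20 (4S,6R,8S,10R)-4,10-bis(tert-butyldimethylsilyloxy)pentacos-1-ene-6,8-diol (C5, C7, C9, C11 all syn)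
Conditions: Et2BOMe, THF/MeOH (4:1), −78 °C; NaBH4; AcOH, then MeOH co-evaporation
Reagents that add atoms: none
Why: Narasaka–Prasad reduction: O9 and the C7 carbonyl form a six-membered diethylboron chelate and external hydride adds axially, which should give the 7,9-syn diol and thus the (7R) centre.

Step 12
Reactants: 20 syn diol
Product: 21 tert-butyl{[(S)-1-{(4R,6S)-6-[(R)-2-(tert-butyldimethylsilyloxy)heptadecyl]-2,2-dimethyl-1,3-dioxan-4-yl}pent-4-en-2-yl]oxy}dimethylsilane (C7/C9 acetonide, cis)
Conditions: Me2C(OMe)2, PPTS (cat.), CH2Cl2, rt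
Reagents that add atoms: 2,2-dimethoxypropane, COC(C)(C)OC
Why: Acid-catalysed transketalisation ties the syn 1,3-diol up as a six-membered acetonide with both substituents equatorial, under conditions too mild to cleave the secondary silyl ethers.

Step 13
Reactants: 21 acetonide alkene
Product: 22 (R)-3-(tert-butyldimethylsilyloxy)-4-{(4R,6S)-6-[(R)-2-(tert-butyldimethylsilyloxy)heptadecyl]-2,2-dimethyl-1,3-dioxan-4-yl}butanal
Conditions: O3, CH2Cl2, −78 °C; PPh3, −78 °C → rt
Reagents that add atoms: ozone, [O-][O+]=O
Why: Ozonolysis of the monosubstituted alkene with reductive work-up gives the C3 aldehyde, and silyl ethers and the acetonide are inert to ozone at low temperature.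

Step 14
Reactants: 22 aldehyde
Product: 23 methyl (2Z,5S)-5-(tert-butyldimethylsilyloxy)-6-{(4R,6S)-6-[(R)-2-(tert-butyldimethylsilyloxy)heptadecyl]-2,2-dimethyl-1,3-dioxan-4-yl}hex-2-enoate
Conditions: (CF3CH2O)2P(O)CH2CO2Me, KN(SiMe3)2, 18-crown-6, THF, −78 °C
Reagents that add atoms: methyl bis(2,2,2-trifluoroethyl)phosphonoacetate, COC(=O)CP(=O)(OCC(F)(F)F)OCC(F)(F)F
Why: Still–Gennari variant of the Horner–Wadsworth–Emmons olefination: the electron-poor phosphonate under dissociating conditions eliminates fast from the kinetic adduct and should give the Z-enoate needed for ring closure, at a temperature where the β-silyloxy aldehyde does not eliminate.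

Step 15
Reactants: 23 Z-enoate
Product: 24 (S)-6-[(2R,4R,6R)-2,4,6-trihydroxyhenicosyl]-5,6-dihydro-2H-pyran-2-one (target)
Conditions: HF (48 % aq.), MeCN, 0 °C → rt
Reagents that add atoms: none
Why: Aqueous HF cleaves both silyl ethers and the acetonide, and the freed O5 hydroxyl lactonises onto the cis-disposed ester (acid-catalysed transesterification to the six-membered ring) without touching any stereocentre.

**Compound list**

1 | (S)-epichlorohydrin | ClC[C@@H]1CO1 | starting material
2 | vinylmagnesium bromide | C=C[Mg]Br | starting material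
3 | (S)-1-chloropent-4-en-2-ol | C=CC[C@H](O)CCl | intermediate
4 | (S)-2-allyloxirane (fragment 1) | C=CC[C@H]1CO1 | intermediate
5 | 1-bromotetradecane | CCCCCCCCCCCCCCBr | starting material
6 | tetradecylmagnesium bromide | CCCCCCCCCCCCCC[Mg]Br | intermediate
7 | (R)-nonadec-1-en-4-ol | CCCCCCCCCCCCCCC[C@@H](O)CC=C | intermediate
8 | tert-butyl (R)-nonadec-1-en-4-yl carbonate | CCCCCCCCCCCCCCC[C@@H](OC(=O)OC(C)(C)C)CC=C | intermediate
9 | (4R,6R)-4-(iodomethyl)-6-pentadecyl-1,3-dioxan-2-one | CCCCCCCCCCCCCCC[C@@H]1C[C@H](CI)OC(=O)O1 | intermediate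
10 | (R)-1-[(R)-oxiran-2-yl]heptadecan-2-ol | CCCCCCCCCCCCCCC[C@@H](O)C[C@@H]1CO1 | intermediate
11 | tert-butyldimethyl({(R)-1-[(R)-oxiran-2-yl]heptadecan-2-yl}oxy)silane (fragment 2) | CCCCCCCCCCCCCCC[C@@H](O[Si](C)(C)C(C)(C)C)C[C@@H]1CO1 | intermediate
12 | 1,3-dithiane | C1CSCSC1 | starting material
13 | 2-lithio-1,3-dithiane | [Li]C1SCCCS1 | intermediate
14 | 2-(tert-butyldimethylsilyl)-1,3-dithiane | CC(C)(C)[Si](C)(C)C1SCCCS1 | intermediate
15 | 2-lithio-2-(tert-butyldimethylsilyl)-1,3-dithiane | CC(C)(C)[Si](C)(C)C1([Li])SCCCS1 | intermediate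
16 | lithium (S)-1-[2-(tert-butyldimethylsilyl)-1,3-dithian-2-yl]pent-4-en-2-olate | C=CC[C@H](O[Li])CC1([Si](C)(C)C(C)(C)C)SCCCS1 | intermediate
17 | 2-lithio-2-[(S)-2-(tert-butyldimethylsilyloxy)pent-4-en-1-yl]-1,3-dithiane | C=CC[C@H](O[Si](C)(C)C(C)(C)C)CC1([Li])SCCCS1 | intermediate
18 | 2-[(S)-2-(tert-butyldimethylsilyloxy)pent-4-en-1-yl]-2-[(2R,4R)-4-(tert-butyldimethylsilyloxy)-2-hydroxynonadecyl]-1,3-dithiane | C=CC[C@H](O[Si](C)(C)C(C)(C)C)CC1(C[C@H](O)C[C@H](O[Si](C)(C)C(C)(C)C)CCCCCCCCCCCCCCC)SCCCS1 | intermediate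
19 | (4S,8R,10R)-4,10-bis(tert-butyldimethylsilyloxy)-8-hydroxypentacos-1-en-6-one | C=CC[C@H](O[Si](C)(C)C(C)(C)C)CC(=O)C[C@H](O)C[C@H](O[Si](C)(C)C(C)(C)C)CCCCCCCCCCCCCCC | intermediate
20 | (4S,6R,8S,10R)-4,10-bis(tert-butyldimethylsilyloxy)pentacos-1-ene-6,8-diol | C=CC[C@H](O[Si](C)(C)C(C)(C)C)C[C@H](O)C[C@H](O)C[C@H](O[Si](C)(C)C(C)(C)C)CCCCCCCCCCCCCCC | intermediate
21 | tert-butyl{[(S)-1-{(4R,6S)-6-[(R)-2-(tert-butyldimethylsilyloxy)heptadecyl]-2,2-dimethyl-1,3-dioxan-4-yl}pent-4-en-2-yl]oxy}dimethylsilane | C=CC[C@H](O[Si](C)(C)C(C)(C)C)C[C@H]1C[C@@H](C[C@H](O[Si](C)(C)C(C)(C)C)CCCCCCCCCCCCCCC)OC(C)(C)O1 | intermediate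
22 | (R)-3-(tert-butyldimethylsilyloxy)-4-{(4R,6S)-6-[(R)-2-(tert-butyldimethylsilyloxy)heptadecyl]-2,2-dimethyl-1,3-dioxan-4-yl}butanal | O=CC[C@H](O[Si](C)(C)C(C)(C)C)C[C@H]1C[C@@H](C[C@H](O[Si](C)(C)C(C)(C)C)CCCCCCCCCCCCCCC)OC(C)(C)O1 | intermediate
23 | methyl (2Z,5S)-5-(tert-butyldimethylsilyloxy)-6-{(4R,6S)-6-[(R)-2-(tert-butyldimethylsilyloxy)heptadecyl]-2,2-dimethyl-1,3-dioxan-4-yl}hex-2-enoate | COC(=O)/C=C\C[C@H](O[Si](C)(C)C(C)(C)C)C[C@H]1C[C@@H](C[C@H](O[Si](C)(C)C(C)(C)C)CCCCCCCCCCCCCCC)OC(C)(C)O1 | intermediate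
24 | (S)-6-[(2R,4R,6R)-2,4,6-trihydroxyhenicosyl]-5,6-dihydro-2H-pyran-2-one | CCCCCCCCCCCCCCC[C@@H](O)C[C@@H](O)C[C@@H](O)C[C@@H]1CC=CC(=O)O1 | target

**Step count**

Total: 15 steps. Longest linear sequence: 14 steps (steps 1–7, then 9–15, from 1 to 24); step 8 is a one-step side branch.

**Steps most likely to fail**

Step 9. What may go wrong: silicon migrates too early or not at all, so that the two epoxides are not taken up in the intended order, or the O9 alkoxide attacks the neighbouring O11 silyl ether and the silyl groups scramble. The fallback sets out from 12 and 4 and comes back at 18. It makes the two C–C bonds in separate operations, with no silyl migration (classical Corey–Seebach double alkylation, two extra steps). 1,3-Dithiane 12 is lithiated (n-BuLi, THF, −30 °C) and opens 4 at C6 to give (S)-1-(1,3-dithian-2-yl)pent-4-en-2-ol F1. Silylation (TBSCl, imidazole, DMF) gives tert-butyl{[(S)-1-(1,3-dithian-2-yl)pent-4-en-2-yl]oxy}dimethylsilane F2. F2 is lithiated at C7 (t-BuLi, THF/HMPA, −78 °C) and opens 11 at C8, with protonation at low temperature, to give 18.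

Step 5. What may go wrong: insufficient facial discrimination when the carbonate captures the iodonium ion, giving a mixture at C9, or competing capture of the iodonium ion by bromide. The fallback sets out from 7 and comes back at 11, bypassing 8, 9 and 10; C9 is set under catalyst control. Compound 7 is silylated (TBSCl, imidazole, DMF) to (R)-tert-butyldimethyl(nonadec-1-en-4-yloxy)silane F3. Epoxidation with mCPBA (CH2Cl2, 0 °C) gives tert-butyldimethyl{[(2R)-1-(oxiran-2-yl)heptadecan-2-yl]oxy}silane F4 as a mixture of both C9 epimers. Jacobsen hydrolytic kinetic resolution follows, with (salen)Co(OAc), a trivalent cobalt complex, and about 0.55 equiv of water relative to the unwanted epimer. The (R,R) enantiomer of the catalyst is expected to hydrolyse (S)-alkyloxiranes; this assignment is made from memory and should be confirmed before use. The resolution should convert the unwanted (9S) epimer into (2S,4R)-4-(tert-butyldimethylsilyloxy)nonadecane-1,2-diol F5, which is removed by chromatography, and leave 11.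

Step 15. What may go wrong: once the acetonide has gone, the C7 hydroxyl adds in conjugate fashion to C3 of the unsaturated ester or lactone (oxa-Michael closure to a tetrahydropyran), or lactonisation stalls at the hydroxy ester while the silyl ethers are only partly cleaved. The fallback sets out from 23 and comes back at 24; the lactone is closed while O7 and O9 are still tied up. Buffered HF·pyridine (pyridine, THF, 0 °C → rt) removes only the two silyl groups and the O5 hydroxyl lactonises (catalytic PPTS, benzene, if needed). This gives (S)-6-({(4R,6R)-6-[(R)-2-hydroxyheptadecyl]-2,2-dimethyl-1,3-dioxan-4-yl}methyl)-5,6-dihydro-2H-pyran-2-one F6. The acetonide is then released last with 80 % aqueous AcOH at rt to give 24.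

**Further compounds**

F1 | step 9 | (S)-1-(1,3-dithian-2-yl)pent-4-en-2-ol | C=CC[C@H](O)CC1SCCCS1
F2 | step 9 | tert-butyl{[(S)-1-(1,3-dithian-2-yl)pent-4-en-2-yl]oxy}dimethylsilane | C=CC[C@H](O[Si](C)(C)C(C)(C)C)CC1SCCCS1
F3 | step 5 | (R)-tert-butyldimethyl(nonadec-1-en-4-yloxy)silane | CCCCCCCCCCCCCCC[C@@H](O[Si](C)(C)C(C)(C)C)CC=C
F4 | step 5 | tert-butyldimethyl{[(2R)-1-(oxiran-2-yl)heptadecan-2-yl]oxy}silane (both epimers at the oxirane carbon) | CCCCCCCCCCCCCCC[C@@H](O[Si](C)(C)C(C)(C)C)CC1CO1
F5 | step 5 | (2S,4R)-4-(tert-butyldimethylsilyloxy)nonadecane-1,2-diol | CCCCCCCCCCCCCCC[C@@H](O[Si](C)(C)C(C)(C)C)C[C@H](O)CO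
F6 | step 15 | (S)-6-({(4R,6R)-6-[(R)-2-hydroxyheptadecyl]-2,2-dimethyl-1,3-dioxan-4-yl}methyl)-5,6-dihydro-2H-pyran-2-one | CCCCCCCCCCCCCCC[C@@H](O)C[C@@H]1C[C@H](C[C@@H]2CC=CC(=O)O2)OC(C)(C)O1
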